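TBS = tert-butyldimethylsilyl (t-BuMe2Si) throughout.

## Analysis of the target

Compound 19 is a flavanone. Benzene ring A is fused through C4a and C8a to the dihydropyranone ring C (O1, C2, C3 and the C4 carbonyl), and ring B sits on C2. Ring A carries hydroxyls at C5, C7 and C8 and a single hydrogen at C6. Ring B carries the 4'-hydroxyl and, at C3', a 3-methylbut-3-enyl chain that ends in a 1,1-disubstituted alkene. C2 is the only stereocentre and is S, so there is no second centre to relay from. Three groups restrict the chemistry:

- The O1–C2 bond is β to the C4 carbonyl and benzylic to a para-oxygenated ring, so base opens ring C to the chalcone and erases C2.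
- The 5,8-hydroquinone and 7,8-catechol arrangement of ring A is oxidised by air as soon as a phenoxide forms.
- The terminal alkene moves into the prenyl position or closes onto O4' under protic acid, and it does not survive hydrogenation.

The hard parts are an isolated benzylic C–O stereocentre, a ring A with four oxygens of which one must be singled out, and a last deprotection that is neither basic, strongly acidic nor reductive. The strategy rests on one feature: O1 joins C8a to the benzylic carbon C2, so (ring A)–O1–C2H–(ring B) is a masked O-aryl oxocarbenium ion. The array C4a=C8a–O1+=C2 is a cationic 2-oxadiene that lacks only C3 and C4. Because C8 is oxygenated, C4a is the only ring A carbon ortho to O1 that can close the ring.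

## Retrosynthetic reasoning

**19 to 18.** The four O–Si bonds are cut last. Silyl ethers are the only phenol protection here that comes off under buffered, non-reductive conditions, which the flavanone, the hydroquinone and the alkene all require.

**18 to 17.** The C4 carbonyl is traced back to a C4 ethyl ether. This is a change of oxidation level only. It keeps the carbonyl, and with it the ring-opening path that racemises C2, out of the molecule until the penultimate step. The forward reaction must remove the C4 hydrogen as hydride without touching the C2 hydrogen.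

**17 to 15 and 16.** The bonds C2–C3 and C4–C4a are cut. This is the only cut that removes ring C and the stereocentre at once and leaves two arenes plus a two-carbon unit. O1–C2 is kept intact in acetal 15, so the product can only be a flavan, never the 4-aryl isomer. Forward, ionisation of 15 must give the O-aryl oxocarbenium ion, which takes up enol ether 16 at C2 and closes onto C4a. A chiral counter-anion has to decide the face of attack at C2.

**15 to 13 and 7.** The acetal C–O bond to ring A is cut. Forward, one methoxy group of dimethyl acetal 13 is exchanged for chloride (14) and phenol 7 is O-alkylated under amine base. Direct acid-catalysed exchange of 7 with 13 is avoided, because under acid the very electron-rich ring A would be C-alkylated and the equilibrium is unfavourable.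

**7 to 1.** Phenol 7 needs a 1,2,3,5-tetraoxygenated benzene with one terminal oxygen of the contiguous triad left free. It is traced to aldehyde 1. The hydrogen bond to the formyl group singles out one ortho hydroxyl (2), which is held as a benzyl ether (3). The formyl carbon is then exchanged for oxygen (4, 5), the new hydroxyl is silylated (6), and hydrogenolysis frees the singled-out oxygen.

**13 to 8 and 10.** Acetal 13 comes from aldehyde 12. Its aryl–CH2 bond is cut to aryl bromide 9 (from 8) and alkylzinc reagent 11 (from 10). The chain is thus installed in its final form by one sp2–sp3 coupling before any sensitive functionality exists.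

## Alternatives that were turned down

**Alternative 1:** ring A ortho-quinone methide plus ring B styrene.
- Disconnection: O1–C2 and C3–C4. C4 is the formyl carbon of salicylaldehyde A2 and ring B enters as styrene A3.
- Forward key step: A2, an orthoformate and a BINOL-derived chiral phosphoric acid give a 4-methoxy ortho-quinone methide, which adds A3 to give the 2,4-cis-4-methoxyflavan A1.
- For: acid-catalysed cycloaddition of ortho-quinone methides with styrenes is an established reaction class. The quinone methide offers a defined binding site to the chiral phosphate, so on precedent for enantiocontrol this alternative is stronger than the chosen route.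
- Against: A3 is a much weaker nucleophile than enol ether 16 and is an acid-sensitive para-alkoxystyrene. The methoxymethyl ethers are acetals that must survive the acid and then need protic acid for removal, which is exactly what cyclises the isopentenyl chain onto O4'. The chain therefore has to be carried as a methyl ketone and methylenated later, which costs steps and clashes with the C4 carbonyl. A2 is a pentasubstituted benzene and takes longer to make than phenol 7.
- Comparison: the chosen route offers a far stronger nucleophile, the side chain in final form and neutral deprotection, at the price of unproven enantiocontrol.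

**Alternative 2:** ring B quinone methide route to the side chain.
- Disconnection: the ArCH2–CH2 bond of the chain, made last.
- Forward key step: flavanone A5 is dehydrated thermally to the ring B ortho-quinone methide, which adds methallylsilane A6 to give chroman A4. Later fragmentation of the β-silyl ether releases the 4'-hydroxyl and the terminal alkene.
- For: the alkene can only appear in the terminal position and is masked until the end. On the integrity of the alkene this alternative is stronger, since the chosen route carries the free alkene through a strong-acid step.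
- Against: it solves the easy bond and leaves ring C and C2 to a separate asymmetric flavanone synthesis of A5. Heating a flavanone with a free 4'-hydroxyl invites ring opening and loss of C2. A4 forms as two epimers.
- Comparison: the chosen route makes the chain in one coupling on the simple arene 9 and spends its effort on ring C and C2, so it is shorter overall.

**Alternative 3:** acylquinone oxa-Michael closure.
- Disconnection: O1–C8a.
- Forward key step: a silver oxidant converts acylhydroquinone A8 into acylquinone A9. The C2 hydroxyl adds to C8a and tautomerisation gives the 5,8-dihydroxyflavanone A7.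
- For: C2 is set beforehand by well-precedented carbonyl chemistry and is not touched in the closure, so stereochemical security is higher than in the chosen route. The 5,8-dihydroxy pattern needs no protection, and the allyl ethers leave under mild palladium catalysis.
- Against: the key step forms only a C–O bond, so the whole carbon skeleton must be assembled first by an asymmetric aldol on a ketone bearing free phenols. A8 is a β-hydroxy ketone that can dehydrate or undergo retro-aldol cleavage. A9 is a strong electrophile and oxidant, so intermolecular addition and over-oxidation of A7 to the quinone compete.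
- Comparison: the chosen route forms two C–C bonds and ring C in one convergent step from two simple arenes, and is clearly shorter.

Key step: step 11

Assumption: the sense of induction of the chiral acid in step 11 cannot be predicted. The acid is used as whichever antipode delivers 2S; both are accessible from (R)- or (S)-BINOL.

## Route

Step 1
Reactants: 1 2,4,6-trihydroxybenzaldehyde
Product: 2 2,4-bis(TBSO)-6-hydroxybenzaldehyde
Conditions: TBSCl (2.1 equiv), imidazole, CH2Cl2/DMF, 0 °C
Reagents that add atoms: tert-butyldimethylsilyl chloride, CC(C)(C)[Si](C)(C)Cl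
Why: Phenol silylation; the 4-OH and one ortho OH react, while the last ortho hydroxyl is held in a hydrogen bond to the formyl oxygen, so two equivalents should stop at the bis-silyl ether (chelation-controlled partial protection of a phloroglucinol aldehyde).

Step 2
Reactants: 2 2,4-bis(TBSO)-6-hydroxybenzaldehyde
Product: 3 2-(benzyloxy)-4,6-bis(TBSO)benzaldehyde
Conditions: BnOH, PPh3, diisopropyl azodicarboxylate, THF, 0 °C → rt
Reagents that add atoms: benzyl alcohol, OCc1ccccc1
Why: Mitsunobu etherification; the chelated phenol is acidic enough as pronucleophile, and the neutral conditions spare the base-labile aryl silyl ethers.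

Step 3
Reactants: 3 2-(benzyloxy)-4,6-bis(TBSO)benzaldehyde
Product: 5 2-(benzyloxy)-4,6-bis(TBSO)phenol, via aryl formate 4 (not isolated)
Conditions: mCPBA, CH2Cl2, 0 °C → rt; then MeOH, Et3N (cat.), 0 °C
Reagents that add atoms: 3-chloroperoxybenzoic acid, O=C(OO)c1cccc(Cl)c1
Why: Baeyer–Villiger oxidation of the aldehyde (the peracid form of the Dakin oxidation); the trioxygenated aryl group migrates in preference to hydrogen, and the formate is cleaved by mild methanolysis. No alkene is present at this stage.

Step 4
Reactants: 5 2-(benzyloxy)-4,6-bis(TBSO)phenol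
Product: 6 1-(benzyloxy)-2,3,5-tris(TBSO)benzene
Conditions: TBSOTf, 2,6-lutidine, CH2Cl2, 0 °C
Reagents that add atoms: tert-butyldimethylsilyl trifluoromethanesulfonate, CC(C)(C)[Si](C)(C)OS(=O)(=O)C(F)(F)F
Why: Silylation of a flanked phenol with a silyl triflate; a silyl shift between the neighbouring oxygens beforehand would not matter, since both end as TBS ethers.

Step 5
Reactants: 6 1-(benzyloxy)-2,3,5-tris(TBSO)benzene
Product: 7 2,3,5-tris(TBSO)phenol
Conditions: H2 (1 atm), 10% Pd on carbon, EtOAc, rt
Reagents that add atoms: none
Why: Hydrogenolysis of the benzyl ether; the conditions are neutral, so the freed hydroxyl does not take a silyl group from its neighbour, and the step precedes the introduction of the alkene.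

Step 6
Reactants: 8 3-bromo-4-hydroxybenzaldehyde
Product: 9 3-bromo-4-(TBSO)benzaldehyde
Conditions: TBSCl, imidazole, CH2Cl2, rt
Reagents that add atoms: tert-butyldimethylsilyl chloride, CC(C)(C)[Si](C)(C)Cl
Why: Standard phenol silylation.

Step 7
Reactants: 10 4-bromo-2-methylbut-1-ene
Product: 11 (3-methylbut-3-en-1-yl)zinc bromide (LiCl complex in THF)
Conditions: Zn dust (activated with BrCH2CH2Br and Me3SiCl), LiCl, THF, 40 °C
Reagents that add atoms: zinc, [Zn]
Why: LiCl-assisted direct insertion of zinc into a primary alkyl bromide; the solution is titrated and used as such.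

Step 8
Reactants: 9 3-bromo-4-(TBSO)benzaldehyde; 11 (3-methylbut-3-en-1-yl)zinc bromide
Product: 12 4-(TBSO)-3-(3-methylbut-3-en-1-yl)benzaldehyde
Conditions: Pd(OAc)2 (2 mol%), 2-dicyclohexylphosphino-2',6'-dimethoxybiphenyl (SPhos, 4 mol%), THF, rt → 40 °C
Reagents that add atoms: none
Why: Negishi coupling; alkylzinc halides tolerate the aldehyde and the aryl silyl ether, and the bulky biaryl phosphine favours reductive elimination over β-hydride elimination, which keeps the alkene in the terminal position.

Step 9
Reactants: 12 4-(TBSO)-3-(3-methylbut-3-en-1-yl)benzaldehyde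
Product: 13 4-(TBSO)-3-(3-methylbut-3-en-1-yl)benzaldehyde dimethyl acetal
Conditions: HC(OMe)3, MeOH, pyridinium p-toluenesulfonate (cat.), rt
Reagents that add atoms: trimethyl orthoformate, COC(OC)OC
Why: Acetalisation driven by the orthoester as dehydrating agent; the weak acid leaves the aryl silyl ether and the alkene untouched.

Step 10
Reactants: 13 4-(TBSO)-3-(3-methylbut-3-en-1-yl)benzaldehyde dimethyl acetal; 7 2,3,5-tris(TBSO)phenol
Product: 15 racemic methyl 2,3,5-tris(TBSO)phenyl acetal of aldehyde 12, via α-chloro ether 14 (not isolated)
Conditions: AcCl (1.05 equiv), ZnBr2 (0.1 mol%), CH2Cl2, 0 °C → rt; then 7, iPr2NEt, CH2Cl2, −40 → 0 °C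
Reagents that add atoms: none
Why: Acyl chloride exchange of one acetal methoxy group for chloride, followed by O-alkylation of the phenol by the α-chloro ether under amine base, as in the formation of alkoxymethyl aryl ethers. Base and low temperature favour attack through oxygen over ring carbon and keep the silyl groups in place; the new acetal centre is racemic and is destroyed in step 11.

Step 11
Reactants: 15 racemic methyl 2,3,5-tris(TBSO)phenyl acetal of aldehyde 12; 16 ethyl vinyl ether
Product: 17 (2S,4S)-4-ethoxy-5,7,8-tris(TBSO)-2-[4-(TBSO)-3-(3-methylbut-3-en-1-yl)phenyl]chromane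
Conditions: imidodiphosphorimidate acid HN[P(=NSO2CF3)(O2C20H10Ar2)]2, Ar = 3,5-(CF3)2C6H3 (5 mol%, its enantiomer chosen for the 2S product), 16 (5 equiv), 5 Å molecular sieves, toluene, −78 → −40 °C; then Et3N, −78 °C
Reagents that add atoms: none
Why: Proposed new method: the confined acid protonates the more basic methoxy oxygen of 15 and methanol leaves, so both enantiomers of the acetal converge on one O-aryl oxocarbenium ion (ring A)–O1+=C2H–(ring B), held as a contact ion pair inside the chiral imidodiphosphorimidate anion. Enol ether 16, by far the strongest π-nucleophile present, attacks C2 on the face left open by the anion and forms C2–C3; this is the enantio-determining event and the only source of the 2S configuration, so C2 is under catalyst control. The resulting O-ethyl oxocarbenium ion at C4 is captured by the ring A carbon ortho to O1 in a six-membered Friedel–Crafts closure (6-exo-trig with respect to the C4=O+ bond, arene carbon C4a as nucleophile), and loss of the arenium proton returns the acid. Ring C is thus closed in a stepwise cationic [4+2] manner, the oxygen counterpart of the Povarov reaction. The closest known reactions are the SnCl4-mediated racemic oxa-Povarov annulation of aryl oxocarbenium ions with alkenes and the chiral phosphoric acid catalysed Povarov reaction of N-aryl imines with vinyl ethers; imidodiphosphorimidates are the acid class known to direct oxocarbenium ions that offer no hydrogen-bond handle. C4 is set in the ring closure, where a chair-like transition state with the C2 aryl group equatorial and the ethoxy group pseudo-equatorial should give the 2,4-cis (4S) isomer; this centre is removed in step 12, so its control is not critical. The step needs chemoselectivity for 16 over the 1,1-disubstituted side-chain alkene (secured by the much higher nucleophilicity of the enol ether and its excess), ring closure over oligomerisation of the vinyl ether (secured by the tetra-oxygenated ring A held next to the cation) and regioselectivity on ring A (secured because C8 already carries a silyloxy group, which leaves one free ortho carbon). Low temperature, sieves that take up methanol and a cold amine quench should keep the product from re-ionising at C2 or C4.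

Step 12
Reactants: 17 (2S,4S)-4-ethoxy-5,7,8-tris(TBSO)-2-[4-(TBSO)-3-(3-methylbut-3-en-1-yl)phenyl]chromane
Product: 18 (2S)-5,7,8-tris(TBSO)-2-[4-(TBSO)-3-(3-methylbut-3-en-1-yl)phenyl]chroman-4-one
Conditions: DDQ (1.5 equiv), CH2Cl2/pH 7 phosphate buffer (10:1), 0 °C
Reagents that add atoms: water, O
Why: Oxidative cleavage of a benzylic ether as in the removal of para-alkoxybenzyl ethers: hydride is taken from C4, which is activated by ring A and by the ethoxy oxygen and whose hydrogen is pseudo-axial in the cis isomer; water adds and the hemiketal collapses to the ketone. C2 is less activated and stays untouched, and the neutral buffer keeps ring C closed.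

Step 13
Reactants: 18 (2S)-5,7,8-tris(TBSO)-2-[4-(TBSO)-3-(3-methylbut-3-en-1-yl)phenyl]chroman-4-one
Product: 19 (2S)-5,7,8-trihydroxy-2-[4-hydroxy-3-(3-methylbut-3-en-1-yl)phenyl]chroman-4-one
Conditions: Bu4NF (4.4 equiv), AcOH (5 equiv), THF, 0 °C → rt, argon; degassed mildly acidic work-up
Reagents that add atoms: none
Why: Fluoride cleavage of aryl silyl ethers; buffering with acetic acid prevents build-up of phenoxide, so the retro-oxa-Michael opening that would racemise C2 and the air oxidation of the hydroquinone are suppressed, and the alkene is inert to these conditions.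

## Compound list

1 | 2,4,6-trihydroxybenzaldehyde | O=Cc1c(O)cc(O)cc1O | starting material
2 | 2,4-bis(TBSO)-6-hydroxybenzaldehyde | O=Cc1c(O)cc(O[Si](C)(C)C(C)(C)C)cc1O[Si](C)(C)C(C)(C)C | intermediate
3 | 2-(benzyloxy)-4,6-bis(TBSO)benzaldehyde | O=Cc1c(OCc2ccccc2)cc(O[Si](C)(C)C(C)(C)C)cc1O[Si](C)(C)C(C)(C)C | intermediate
4 | 2-(benzyloxy)-4,6-bis(TBSO)phenyl formate (not isolated) | O=COc1c(OCc2ccccc2)cc(O[Si](C)(C)C(C)(C)C)cc1O[Si](C)(C)C(C)(C)C | intermediate
5 | 2-(benzyloxy)-4,6-bis(TBSO)phenol | Oc1c(OCc2ccccc2)cc(O[Si](C)(C)C(C)(C)C)cc1O[Si](C)(C)C(C)(C)C | intermediate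
6 | 1-(benzyloxy)-2,3,5-tris(TBSO)benzene | CC(C)(C)[Si](C)(C)Oc1c(OCc2ccccc2)cc(O[Si](C)(C)C(C)(C)C)cc1O[Si](C)(C)C(C)(C)C | intermediate
7 | 2,3,5-tris(TBSO)phenol | CC(C)(C)[Si](C)(C)Oc1c(O)cc(O[Si](C)(C)C(C)(C)C)cc1O[Si](C)(C)C(C)(C)C | intermediate
8 | 3-bromo-4-hydroxybenzaldehyde | O=Cc1ccc(O)c(Br)c1 | starting material
9 | 3-bromo-4-(TBSO)benzaldehyde | O=Cc1ccc(O[Si](C)(C)C(C)(C)C)c(Br)c1 | intermediate
10 | 4-bromo-2-methylbut-1-ene | C=C(C)CCBr | starting material
11 | (3-methylbut-3-en-1-yl)zinc bromide (LiCl complex, THF solution) | C=C(C)CC[Zn]Br | intermediate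
12 | 4-(TBSO)-3-(3-methylbut-3-en-1-yl)benzaldehyde | C=C(C)CCc1cc(C=O)ccc1O[Si](C)(C)C(C)(C)C | intermediate
13 | 4-(TBSO)-3-(3-methylbut-3-en-1-yl)benzaldehyde dimethyl acetal | C=C(C)CCc1cc(C(OC)OC)ccc1O[Si](C)(C)C(C)(C)C | intermediate
14 | racemic α-chloro methyl ether of aldehyde 12 (not isolated) | C=C(C)CCc1cc(C(Cl)OC)ccc1O[Si](C)(C)C(C)(C)C | intermediate
15 | racemic methyl 2,3,5-tris(TBSO)phenyl acetal of aldehyde 12 | C=C(C)CCc1cc(C(OC)Oc2cc(O[Si](C)(C)C(C)(C)C)cc(O[Si](C)(C)C(C)(C)C)c2O[Si](C)(C)C(C)(C)C)ccc1O[Si](C)(C)C(C)(C)C | intermediate
16 | ethyl vinyl ether | C=COCC | starting material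
17 | (2S,4S)-4-ethoxy-5,7,8-tris(TBSO)-2-[4-(TBSO)-3-(3-methylbut-3-en-1-yl)phenyl]chromane | C=C(C)CCc1cc([C@@H]2C[C@H](OCC)c3c(O[Si](C)(C)C(C)(C)C)cc(O[Si](C)(C)C(C)(C)C)c(O[Si](C)(C)C(C)(C)C)c3O2)ccc1O[Si](C)(C)C(C)(C)C | intermediate
18 | (2S)-5,7,8-tris(TBSO)-2-[4-(TBSO)-3-(3-methylbut-3-en-1-yl)phenyl]chroman-4-one | C=C(C)CCc1cc([C@@H]2CC(=O)c3c(O[Si](C)(C)C(C)(C)C)cc(O[Si](C)(C)C(C)(C)C)c(O[Si](C)(C)C(C)(C)C)c3O2)ccc1O[Si](C)(C)C(C)(C)C | intermediate
19 | (2S)-5,7,8-trihydroxy-2-[4-hydroxy-3-(3-methylbut-3-en-1-yl)phenyl]chroman-4-one | C=C(C)CCc1cc([C@@H]2CC(=O)c3c(O)cc(O)c(O)c3O2)ccc1O | target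

## Step count and risks

Total step count: 13. Longest linear sequence: 9 steps (1 to 19 through steps 1–5 and 10–13). The ring B branch from 8 takes 7 steps (6, 8, 9, 10–13), with step 7 as a one-step side branch.

**Step 11 (key step).**
- What may go wrong:
  - Facial discrimination in the ion pair may be poor, because the oxocarbenium ion has no hydrogen-bond donor to anchor it in the anion.
  - Ionisation may run in the wrong sense, with loss of the ring A phenol and capture of the resulting methyl oxocarbenium ion by the enol ether.
  - The enol ether may oligomerise cationically.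
  - The acid may shift the side-chain double bond.
  - The 4-ethoxy product may re-ionise and eliminate to the flav-3-ene.
- Fallback (known chemistry), setting out from 15 and returning at 18: 15 is ionised with stoichiometric SnCl4 in CH2Cl2 at −78 °C in the presence of 16, the known racemic oxa-Povarov annulation, to give the racemic cis-4-ethoxyflavan F1. Wet DDQ as in step 12 gives the racemic flavanone F2. Kinetic resolution of F2 by asymmetric transfer hydrogenation (RuCl[(R,R)-TsDPEN](p-cymene) or its antipode, HCO2H/Et3N, EtOAc) reduces the 2R ketone to the (2R,4R)-cis-flavan-4-ol F3 and leaves the 2S ketone, which is 18. Half of the material is sacrificed.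

**Step 10.**
- What may go wrong: C-alkylation of the electron-rich ring A in place of O-alkylation; migration of a silyl group from the neighbouring oxygen to the reacting phenol oxygen; hydrolysis of the very ionisable chloro ether.
- Fallback, setting out from 13 and 7 and returning at 15: 13 is treated with Et3SiOTf and 2,4,6-collidine (CH2Cl2, 0 °C), which turns one methoxy group into the N-(α-methoxybenzyl)collidinium triflate F4. Phenol 7 is then added to this buffered, halide-free electrophile and displaces collidine to give 15.

**Step 12.**
- What may go wrong: oxidative desilylation of the para-disilyloxy ring A to a quinone; hydride abstraction at C2; sluggish reaction of any trans epimer, whose C4 hydrogen lies in the ring plane.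
- Fallback, setting out from 17 and returning at 18: the benzylic ether is hydrolysed with pyridinium p-toluenesulfonate in wet acetone to the (2S)-flavan-4-ol F5 (both C4 epimers). F5 is oxidised with Dess–Martin periodinane buffered with NaHCO3 in CH2Cl2 to 18.

**Step 8.**
- What may go wrong: migration of the double bond through β-hydride elimination and re-insertion on palladium; slow oxidative addition next to the bulky silyloxy group.
- Fallback, setting out from 9 and returning at 13: 9 is converted with HC(OMe)3, MeOH and catalytic pyridinium p-toluenesulfonate into the bromo dimethyl acetal F6. A Heck reaction with but-3-en-2-one (Pd(OAc)2, P(o-tol)3, Et3N, DMF, 90 °C) gives the (E)-enone F7. Hydrogenation of the C=C bond (H2, 10% Pd on carbon, EtOAc, trace Et3N) gives the methyl ketone F8. Wittig methylenation (Ph3P=CH2 from Ph3PCH3Br and NaN(SiMe3)2, THF, 0 °C) gives 13.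

## Further compounds

F1 | step 11 | racemic cis-4-ethoxyflavan tetra-TBS ether (racemate of 17; one enantiomer drawn) | C=C(C)CCc1cc([C@@H]2C[C@H](OCC)c3c(O[Si](C)(C)C(C)(C)C)cc(O[Si](C)(C)C(C)(C)C)c(O[Si](C)(C)C(C)(C)C)c3O2)ccc1O[Si](C)(C)C(C)(C)C
F2 | step 11 | racemic flavanone tetra-TBS ether (racemate of 18) | C=C(C)CCc1cc(C2CC(=O)c3c(O[Si](C)(C)C(C)(C)C)cc(O[Si](C)(C)C(C)(C)C)c(O[Si](C)(C)C(C)(C)C)c3O2)ccc1O[Si](C)(C)C(C)(C)C
F3 | step 11 | (2R,4R)-5,7,8-tris(TBSO)-2-[4-(TBSO)-3-(3-methylbut-3-en-1-yl)phenyl]chroman-4-ol | C=C(C)CCc1cc([C@H]2C[C@@H](O)c3c(O[Si](C)(C)C(C)(C)C)cc(O[Si](C)(C)C(C)(C)C)c(O[Si](C)(C)C(C)(C)C)c3O2)ccc1O[Si](C)(C)C(C)(C)C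
F4 | step 10 | racemic 1-{methoxy[4-(TBSO)-3-(3-methylbut-3-en-1-yl)phenyl]methyl}-2,4,6-trimethylpyridinium triflate | C=C(C)CCc1cc(C(OC)[n+]2c(C)cc(C)cc2C)ccc1O[Si](C)(C)C(C)(C)C.[O-]S(=O)(=O)C(F)(F)F
F5 | step 12 | (2S)-5,7,8-tris(TBSO)-2-[4-(TBSO)-3-(3-methylbut-3-en-1-yl)phenyl]chroman-4-ol (C4 epimers) | C=C(C)CCc1cc([C@@H]2CC(O)c3c(O[Si](C)(C)C(C)(C)C)cc(O[Si](C)(C)C(C)(C)C)c(O[Si](C)(C)C(C)(C)C)c3O2)ccc1O[Si](C)(C)C(C)(C)C
F6 | step 8 | 3-bromo-4-(TBSO)benzaldehyde dimethyl acetal | COC(OC)c1ccc(O[Si](C)(C)C(C)(C)C)c(Br)c1
F7 | step 8 | (E)-4-[2-(TBSO)-5-(dimethoxymethyl)phenyl]but-3-en-2-one | CC(=O)/C=C/c1cc(C(OC)OC)ccc1O[Si](C)(C)C(C)(C)C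
F8 | step 8 | 4-[2-(TBSO)-5-(dimethoxymethyl)phenyl]butan-2-one | CC(=O)CCc1cc(C(OC)OC)ccc1O[Si](C)(C)C(C)(C)C
A1 | alternative 1 | (2S,4S)-cis-4-methoxyflavan with methoxymethyl ethers and methyl ketone side chain | CC(=O)CCc1cc([C@@H]2C[C@H](OC)c3c(OCOC)cc(OCOC)c(OCOC)c3O2)ccc1OCOC
A2 | alternative 1 | 2-hydroxy-3,4,6-tris(methoxymethoxy)benzaldehyde | O=Cc1c(O)c(OCOC)c(OCOC)cc1OCOC
A3 | alternative 1 | 4-[2-(methoxymethoxy)-5-vinylphenyl]butan-2-one | CC(=O)CCc1cc(C=C)ccc1OCOC
A4 | alternative 2 | ring B 2-methyl-2-(trimethylsilylmethyl)chroman adduct of the (2S)-flavanone (both epimers at the quaternary carbon) | C[Si](C)(C)CC1(C)CCc2cc([C@@H]3CC(=O)c4c(O[Si](C)(C)C(C)(C)C)cc(O[Si](C)(C)C(C)(C)C)c(O[Si](C)(C)C(C)(C)C)c4O3)ccc2O1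
A5 | alternative 2 | (2S)-2-[4-hydroxy-3-(hydroxymethyl)phenyl]-5,7,8-tris(TBSO)chroman-4-one | OCc1cc([C@@H]2CC(=O)c3c(O[Si](C)(C)C(C)(C)C)cc(O[Si](C)(C)C(C)(C)C)c(O[Si](C)(C)C(C)(C)C)c3O2)ccc1O
A6 | alternative 2 | methallyltrimethylsilane | C=C(C)C[Si](C)(C)C
A7 | alternative 3 | (2S)-7,4'-di-O-allyl ether of the target flavanone | C=C(C)CCc1cc([C@@H]2CC(=O)c3c(O)cc(OCC=C)c(O)c3O2)ccc1OCC=C
A8 | alternative 3 | (S)-1-[4-(allyloxy)-2,5-dihydroxyphenyl]-3-[4-(allyloxy)-3-(3-methylbut-3-en-1-yl)phenyl]-3-hydroxypropan-1-one | C=C(C)CCc1cc([C@@H](O)CC(=O)c2cc(O)c(OCC=C)cc2O)ccc1OCC=C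
A9 | alternative 3 | 2-acyl-5-(allyloxy)-1,4-benzoquinone derived from A8 | C=C(C)CCc1cc([C@@H](O)CC(=O)C2=CC(=O)C(OCC=C)=CC2=O)ccc1OCC=C
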